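**Plan**
Ring A is the central benzene: C1 carries the 2-(3-methoxyphenyl)ethyl chain (ring B), C2, C4 and C6 the 4-hydroxybenzyl arms, C3 the OH and C5 the OMe.
Enabling feature: the C3 oxygen and the C4 benzylic carbon sit on adjacent ring A carbons and the C5 methoxy group flanks C4. A C3–C4 aryne is therefore polarized to take an oxygen nucleophile at C3 and an acyl carbon at C4.
Cuts, in retrosynthetic order: three O–benzyl bonds and the C4 methylene (back to a ketone); C3–O together with C4–C(=O) (aryne plus 4-benzyloxybenzoic acid); C4–Si and C3–OTf (back to a phenol); C2–CH2 and C6–CH2 (Negishi); the central C–C of the bridge (olefination).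
Forward: no ring is built. Ring B is joined to ring A, the C2 and C6 arms are coupled on, the aryne precursor is made at C3/C4, the third arm enters by aryne insertion, and deoxygenation and debenzylation finish the route.
The target has no stereocentre. The only stereo element on the way, the E alkene of the stilbene, is erased by hydrogenation.

Key step: step 11

Assumption: the four starting materials are taken as catalogue compounds. The phenol oxygen first present at C3 leaves with the triflate, and the C3 oxygen of the target comes from the carboxylic acid.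

**Step 1**
Reactants: 1 3-hydroxy-5-methoxybenzaldehyde; 2 diethyl (3-methoxybenzyl)phosphonate
Product: 3 (E)-3-methoxy-5-[2-(3-methoxyphenyl)ethenyl]phenol
Conditions: KOtBu (2.3 equiv), THF, 0 °C to rt; aq HCl
Reagents that add atoms: none
Why: Horner–Wadsworth–Emmons olefination in which the first equivalent of base parks the phenol as a phenoxide that is meta to the formyl group and so does not deactivate it by resonance, while the benzylic phosphonate anion gives the E-stilbene, whose geometry is irrelevant because step 2 saturates it.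

**Step 2**
Reactants: 3 (E)-3-methoxy-5-[2-(3-methoxyphenyl)ethenyl]phenol
Product: 4 3-methoxy-5-[2-(3-methoxyphenyl)ethyl]phenol
Conditions: H2 (1 atm), Pd/C, EtOAc/MeOH, rt
Reagents that add atoms: none
Why: Catalytic hydrogenation of a 1,2-diarylethene over Pd/C is fast at ambient pressure and leaves the aryl methyl ethers and the phenol untouched.

**Step 3**
Reactants: 4 3-methoxy-5-[2-(3-methoxyphenyl)ethyl]phenol
Product: 5 2,4-dibromo-5-methoxy-3-[2-(3-methoxyphenyl)ethyl]phenol (bromine at ring A C2 and C6, C4 still H)
Conditions: NBS (2.05 equiv), CH2Cl2, −20 to 0 °C, dark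
Reagents that add atoms: N-bromosuccinimide, O=C1CCC(=O)N1Br
Why: Electrophilic aromatic bromination in which the resorcinol-type ring A far outpaces the anisole-type ring B, and 5-alkylresorcinol derivatives take two bromines at the positions flanking the alkyl chain (each para to one oxygen and ortho to the other) before the position between the two oxygens reacts.

**Step 4**
Reactants: 5 2,4-dibromo-5-methoxy-3-[2-(3-methoxyphenyl)ethyl]phenol
Product: 6 triisopropylsilyl ether of 5
Conditions: TIPSCl, imidazole, DMF, rt
Reagents that add atoms: chlorotriisopropylsilane, CC(C)[Si](Cl)(C(C)C)C(C)C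
Why: Standard phenol silylation that removes the acidic proton and the phenoxide donation before the coupling, gives an ether inert to organozinc reagents, and can later be undone with fluoride without touching benzyl ethers.

**Step 5**
Reactants: 7 4-benzyloxybenzyl chloride
Product: 8 4-benzyloxybenzylzinc chloride (titrated THF solution, used as such)
Conditions: Zn dust, LiCl, THF, 25 °C
Reagents that add atoms: zinc, [Zn]
Why: LiCl-promoted direct insertion of zinc into a benzylic chloride runs at room temperature, keeps Wurtz-type homocoupling low and tolerates the aryl benzyl ether.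

**Step 6**
Reactants: 6 triisopropylsilyl ether of 5; 8 4-benzyloxybenzylzinc chloride
Product: 9 2,4-bis(4-benzyloxybenzyl)-5-methoxy-3-[2-(3-methoxyphenyl)ethyl]phenyl triisopropylsilyl ether (arms at ring A C2 and C6)
Conditions: 8 (3 equiv), Pd(OAc)2 (5 mol %), SPhos (10 mol %), THF, 50 °C
Reagents that add atoms: none
Why: Twofold Negishi coupling of a benzylic zinc chloride with aryl bromides, in which the bulky electron-rich biarylphosphine lets zerovalent palladium insert into di-ortho-substituted electron-rich C–Br bonds, the benzylpalladium intermediate has no β-hydrogen, and the silyl and benzyl ethers are inert.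

**Step 7**
Reactants: 9 bis(benzyl) triisopropylsilyl ether
Product: 10 2,4-bis(4-benzyloxybenzyl)-5-methoxy-3-[2-(3-methoxyphenyl)ethyl]phenol
Conditions: Bu4NF, AcOH, THF, 0 °C to rt
Reagents that add atoms: none
Why: Fluoride cleavage of an aryl silyl ether driven by Si–F bond formation, buffered with acetic acid so that the electron-rich phenoxide does not linger, with benzyl and methyl ethers unaffected.

**Step 8**
Reactants: 10 2,4-bis(4-benzyloxybenzyl)-5-methoxy-3-[2-(3-methoxyphenyl)ethyl]phenol
Product: 11 2,4-bis(4-benzyloxybenzyl)-6-bromo-5-methoxy-3-[2-(3-methoxyphenyl)ethyl]phenol (bromine at ring A C4)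
Conditions: NBS (1.0 equiv), iPr2NH (10 mol %), CH2Cl2, −20 to 0 °C, dark
Reagents that add atoms: N-bromosuccinimide, O=C1CCC(=O)N1Br
Why: Amine-catalysed ortho-bromination of a phenol, where C4 is the only free position of ring A, lies ortho to both oxygens, and belongs to a free phenol ring far more nucleophilic than the aryl ether rings elsewhere in the molecule.

**Step 9**
Reactants: 11 C4-bromophenol
Product: 12 trimethylsilyl ether of 11
Conditions: (Me3Si)2NH, THF, reflux; volatiles removed in vacuo
Reagents that add atoms: hexamethyldisilazane, C[Si](C)(C)N[Si](C)(C)C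
Why: O-silylation with hexamethyldisilazane gives only ammonia as co-product, so the hydrolytically labile trimethylsilyl ether is obtained by evaporation without aqueous work-up.

**Step 10**
Reactants: 12 trimethylsilyl ether of 11
Product: 15 2,4-bis(4-benzyloxybenzyl)-5-methoxy-3-[2-(3-methoxyphenyl)ethyl]-6-(trimethylsilyl)phenyl trifluoromethanesulfonate (ring A: C3 OTf, C4 SiMe3), via C4-lithio silyl ether 13 (not isolated), via lithium 2-silylphenoxide 14 (not isolated)
Conditions: nBuLi (1.1 equiv), THF, −100 to −78 °C; Tf2O (1.2 equiv), −100 to −78 °C; aq NaHCO3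
Reagents that add atoms: trifluoromethanesulfonic anhydride, O=S(=O)(OS(=O)(=O)C(F)(F)F)C(F)(F)F
Why: Bromine–lithium exchange at low temperature outruns deprotonation of the diarylmethane and benzyl ether CH2 groups, aryllithium 13 takes silicon from the neighbouring oxygen (retro-Brook 1,3-shift from O to C), and phenoxide 14 is trapped by Tf2O, which is the standard entry to ortho-silylaryl triflates from ortho-bromophenols.

**Step 11**
Reactants: 15 ring A silyl triflate; 16 4-benzyloxybenzoic acid
Product: 19 [3,5-bis(4-benzyloxybenzyl)-2-hydroxy-6-methoxy-4-[2-(3-methoxyphenyl)ethyl]phenyl](4-benzyloxyphenyl)methanone (ring A: C3 OH, C4 4-benzyloxybenzoyl), via C3–C4 aryne 17 (not isolated), via C4 aryl anion ester 18 (not isolated)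
Conditions: 16 (1.3 equiv) and CsF (4 equiv) premixed, THF (0.05 M), sealed tube, 125 °C; aq NH4Cl
Reagents that add atoms: none
Why: Fluoride attacks the C4 silicon and triflate leaves C3, releasing aryne 17 slowly because CsF is barely soluble in THF. The carboxylate oxygen of 16 adds to C3, the aryne carbon remote from the C5 methoxy group, because the inductively withdrawing oxygen substituent widens the internal angle at C3 and stabilizes the charge that builds at the adjacent C4 (aryl anion 18). In the hot, aprotic, weakly polar medium this anion should attack its own ester carbonyl through a four-membered transition state faster than it finds a proton, and collapse of the adduct moves the aroyl group from oxygen to C4, giving the C3 phenoxide and, after work-up, 19. The reaction type is the known fluoride-induced insertion of arynes into the C–O bond of carboxylic acids, in essence an anionic Fries-type acyl shift, which leads to ortho-hydroxyaryl ketones. Two bonds form (C3–O and C4–C(=O)), no ring closes and no stereocentre arises. The step needs the right orientation of addition, secured by the C5 methoxy group against the modest steric bias of the C2 benzyl arm toward a small oxygen nucleophile; it also needs acyl shift over protonation, secured by excess CsF that holds 16 as carboxylate, by dilution, by temperature and by the C2 arm buttressing the ester toward C4.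

**Step 12**
Reactants: 19 ortho-hydroxyaryl ketone
Product: 22 2,4,6-tris(4-benzyloxybenzyl)-3-methoxy-5-[2-(3-methoxyphenyl)ethyl]phenol, via aryl ethyl carbonate 20 (not isolated), via ortho-quinone methide 21 (not isolated)
Conditions: ClCO2Et, Et3N, THF, 0 °C; then NaBH4, THF/H2O, 0 °C to rt
Reagents that add atoms: none
Why: Ortho-hydroxyl-assisted deoxygenation of an aryl ketone under basic conditions, in which borohydride reduces the ketone of 20, the ethoxycarbonyl group moves to the new benzylic alkoxide and is expelled by the freed C3 phenoxide to give 21, and 21 takes a second hydride at its exocyclic carbon, so the C4 methylene is reached without acid that could ionize the electron-rich diarylmethane arms or the benzyl ethers.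

**Step 13**
Reactants: 22 tris(4-benzyloxybenzyl) phenol
Product: 23 2,4,6-tris(4-hydroxybenzyl)-3-methoxy-5-[2-(3-methoxyphenyl)ethyl]phenol (target, CNP0285788.0)
Conditions: H2 (1 atm), Pd/C, EtOAc/EtOH, rt
Reagents that add atoms: none
Why: Hydrogenolysis of the three aryl benzyl ethers over Pd/C is standard, and the diarylmethane C–C bonds, the bibenzyl bridge and the two aryl methyl ethers are inert under these conditions.

**Compound list**
1 | 3-hydroxy-5-methoxybenzaldehyde | COc1cc(O)cc(C=O)c1 | starting material
2 | diethyl (3-methoxybenzyl)phosphonate | CCOP(=O)(Cc1cccc(OC)c1)OCC | starting material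
3 | (E)-3-methoxy-5-[2-(3-methoxyphenyl)ethenyl]phenol | COc1cccc(/C=C/c2cc(O)cc(OC)c2)c1 | intermediate
4 | 3-methoxy-5-[2-(3-methoxyphenyl)ethyl]phenol | COc1cccc(CCc2cc(O)cc(OC)c2)c1 | intermediate
5 | 2,4-dibromo-5-methoxy-3-[2-(3-methoxyphenyl)ethyl]phenol | COc1cccc(CCc2c(Br)c(O)cc(OC)c2Br)c1 | intermediate
6 | triisopropylsilyl ether of 5 | COc1cccc(CCc2c(Br)c(O[Si](C(C)C)(C(C)C)C(C)C)cc(OC)c2Br)c1 | intermediate
7 | 4-benzyloxybenzyl chloride | ClCc1ccc(OCc2ccccc2)cc1 | starting material
8 | 4-benzyloxybenzylzinc chloride (THF solution) | Cl[Zn]Cc1ccc(OCc2ccccc2)cc1 | intermediate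
9 | 2,4-bis(4-benzyloxybenzyl)-5-methoxy-3-[2-(3-methoxyphenyl)ethyl]phenyl triisopropylsilyl ether | COc1cccc(CCc2c(Cc3ccc(OCc4ccccc4)cc3)c(O[Si](C(C)C)(C(C)C)C(C)C)cc(OC)c2Cc2ccc(OCc3ccccc3)cc2)c1 | intermediate
10 | 2,4-bis(4-benzyloxybenzyl)-5-methoxy-3-[2-(3-methoxyphenyl)ethyl]phenol | COc1cccc(CCc2c(Cc3ccc(OCc4ccccc4)cc3)c(O)cc(OC)c2Cc2ccc(OCc3ccccc3)cc2)c1 | intermediate
11 | 2,4-bis(4-benzyloxybenzyl)-6-bromo-5-methoxy-3-[2-(3-methoxyphenyl)ethyl]phenol | COc1cccc(CCc2c(Cc3ccc(OCc4ccccc4)cc3)c(O)c(Br)c(OC)c2Cc2ccc(OCc3ccccc3)cc2)c1 | intermediate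
12 | trimethylsilyl ether of 11 | COc1cccc(CCc2c(Cc3ccc(OCc4ccccc4)cc3)c(O[Si](C)(C)C)c(Br)c(OC)c2Cc2ccc(OCc3ccccc3)cc2)c1 | intermediate
13 | C4-lithio trimethylsilyl ether (formed in the flask) | COc1cccc(CCc2c(Cc3ccc(OCc4ccccc4)cc3)c(O[Si](C)(C)C)c([Li])c(OC)c2Cc2ccc(OCc3ccccc3)cc2)c1 | intermediate
14 | lithium phenoxide with C4 trimethylsilyl group (formed in the flask) | [Li+].COc1cccc(CCc2c(Cc3ccc(OCc4ccccc4)cc3)c([O-])c([Si](C)(C)C)c(OC)c2Cc2ccc(OCc3ccccc3)cc2)c1 | intermediate
15 | ring A silyl triflate (C3 OTf, C4 SiMe3) | COc1cccc(CCc2c(Cc3ccc(OCc4ccccc4)cc3)c(OS(=O)(=O)C(F)(F)F)c([Si](C)(C)C)c(OC)c2Cc2ccc(OCc3ccccc3)cc2)c1 | intermediate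
16 | 4-benzyloxybenzoic acid | O=C(O)c1ccc(OCc2ccccc2)cc1 | starting material
17 | C3–C4 aryne of ring A (formed in the flask) | COc1cccc(CCC2=C(Cc3ccc(OCc4ccccc4)cc3)C#CC(OC)=C2Cc2ccc(OCc3ccccc3)cc2)c1 | intermediate
18 | C3 4-benzyloxybenzoate ester with aryl anion at C4, cesium salt (formed in the flask) | [Cs+].COc1cccc(CCc2c(Cc3ccc(OCc4ccccc4)cc3)c(OC(=O)c3ccc(OCc4ccccc4)cc3)[c-]c(OC)c2Cc2ccc(OCc3ccccc3)cc2)c1 | intermediate
19 | ortho-hydroxyaryl ketone (C3 OH, C4 4-benzyloxybenzoyl) | COc1cccc(CCc2c(Cc3ccc(OCc4ccccc4)cc3)c(O)c(C(=O)c3ccc(OCc4ccccc4)cc3)c(OC)c2Cc2ccc(OCc3ccccc3)cc2)c1 | intermediate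
20 | C3 ethyl carbonate of 19 (formed in the flask) | COc1cccc(CCc2c(Cc3ccc(OCc4ccccc4)cc3)c(OC(=O)OCC)c(C(=O)c3ccc(OCc4ccccc4)cc3)c(OC)c2Cc2ccc(OCc3ccccc3)cc2)c1 | intermediate
21 | ortho-quinone methide, C3 carbonyl and C4 exocyclic 4-benzyloxybenzylidene, alkene geometry not fixed (formed in the flask) | COc1cccc(CCC2=C(Cc3ccc(OCc4ccccc4)cc3)C(=O)C(=Cc3ccc(OCc4ccccc4)cc3)C(OC)=C2Cc2ccc(OCc3ccccc3)cc2)c1 | intermediate
22 | 2,4,6-tris(4-benzyloxybenzyl)-3-methoxy-5-[2-(3-methoxyphenyl)ethyl]phenol | COc1cccc(CCc2c(Cc3ccc(OCc4ccccc4)cc3)c(O)c(Cc3ccc(OCc4ccccc4)cc3)c(OC)c2Cc2ccc(OCc3ccccc3)cc2)c1 | intermediate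
23 | 2,4,6-tris(4-hydroxybenzyl)-3-methoxy-5-[2-(3-methoxyphenyl)ethyl]phenol | COc1cccc(CCc2c(Cc3ccc(O)cc3)c(O)c(Cc3ccc(O)cc3)c(OC)c2Cc2ccc(O)cc2)c1 | target

**Step count**
Total step count: 13.
Longest linear sequence: 12 (steps 1–4 and 6–13, from 1). Step 5 is a one-step side branch.

**Steps most likely to fail**

Step 11. The C4 aryl anion may pick up a proton before the acyl group shifts, which would amount to plain O-arylation. The addition may turn around under the steric push of the C2 arm. The aryne may also be consumed by THF or by the product phenoxide. The fallback reaches the same type of aryl anion without an aryne and sets out from 11. Steglich esterification of 11 with 16 (DCC, DMAP, CH2Cl2) should give the 2-bromoaryl 4-benzyloxybenzoate F1. Treatment with sBuLi in THF/Et2O at −95 °C should exchange the C4 bromine. The resulting C4-lithio ester F2 should pass its aroyl group from oxygen to C4, an anionic Fries-type shift triggered by halogen–metal exchange. Quenching with aq NH4Cl comes back to the route at 19. Both new bonds are then placed by the bromine and the phenol oxygen rather than by aryne polarization.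

Step 6. Oxidative addition into two di-ortho-substituted, electron-rich C–Br bonds may be slow. The coupling could then stall after one arm, or hydrodebromination and homocoupling of the benzylzinc reagent could take over. The fallback reverses the roles of the partners and sets out from 6. Treatment with tBuLi (4.4 equiv) in THF at −78 °C should give the C2,C6-dilithio arene F3, since the bulky triisopropylsilyl group resists the O-to-C shift at this temperature. ZnCl2 should convert F3 into the C2,C6-bis(chlorozincio) arene F4. Coupling of F4 with benzyl chloride 7 (Pd(OAc)2, SPhos, THF, rt to 50 °C) places the easy oxidative addition on the unhindered benzylic chloride and comes back at 9.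

Step 12. Acylation of the hindered, hydrogen-bonded C3 phenol may be sluggish. The carbonate may hydrolyse before hydride reaches the twisted ketone, which would stop the cascade short of the methylene. The fallback replaces hydride capture of a quinone methide by hydrogenolytic C–O cleavage and sets out from 19. LiAlH4 in THF at 0 °C should give the racemic ortho-hydroxybenzhydrol F5. H2 over Pd/C in EtOH/AcOH should then cleave the doubly benzylic C–OH bond and the three benzyl ethers in one operation, coming back at 23 and bypassing 22.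

**Further compounds**
F1 | step 11 | 2,4-bis(4-benzyloxybenzyl)-6-bromo-5-methoxy-3-[2-(3-methoxyphenyl)ethyl]phenyl 4-benzyloxybenzoate | COc1cccc(CCc2c(Cc3ccc(OCc4ccccc4)cc3)c(OC(=O)c3ccc(OCc4ccccc4)cc3)c(Br)c(OC)c2Cc2ccc(OCc3ccccc3)cc2)c1
F2 | step 11 | C4-lithio analogue of F1 | COc1cccc(CCc2c(Cc3ccc(OCc4ccccc4)cc3)c(OC(=O)c3ccc(OCc4ccccc4)cc3)c([Li])c(OC)c2Cc2ccc(OCc3ccccc3)cc2)c1
F3 | step 6 | C2,C6-dilithio arene from 6 | COc1cccc(CCc2c([Li])c(O[Si](C(C)C)(C(C)C)C(C)C)cc(OC)c2[Li])c1
F4 | step 6 | C2,C6-bis(chlorozincio) arene from 6 | COc1cccc(CCc2c([Zn]Cl)c(O[Si](C(C)C)(C(C)C)C(C)C)cc(OC)c2[Zn]Cl)c1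
F5 | step 12 | racemic 2,4-bis(4-benzyloxybenzyl)-6-[(4-benzyloxyphenyl)(hydroxy)methyl]-5-methoxy-3-[2-(3-methoxyphenyl)ethyl]phenol | COc1cccc(CCc2c(Cc3ccc(OCc4ccccc4)cc3)c(O)c(C(O)c3ccc(OCc4ccccc4)cc3)c(OC)c2Cc2ccc(OCc3ccccc3)cc2)c1
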